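The chemist watching the spring flask must choose what to do at 25 h, so we count how much turnover each catalyst dose buys.

| flask | left-handed substrate | right-handed substrate | coupling partner | free catalyst | impurity | remark | time |
|---|---|---|---|---|---|---|---|
| spring | 0.25 M | 0.25 M | 0.375 M | 1.2 mM | 0.47 mM | the very flask that is asked about, followed so far |  |
| summer | 0.25 M | 0.25 M | 0.375 M | 0.80 mM | 0.47 mM | run made earlier |  |
| flask | 0.25 M | 0.25 M | 0.375 M | 1.2 mM | 0.47 mM |  | 25 h |

- spring (time / h: left-handed product / %, left-handed substrate / %): 1.50: 15, 39; 5.00: 19, 31; 8.00: 22, 25; 15.0: 22, 28; 20.0: 22, 29; 25.0: 22, 27
- summer (time / min: left-handed product / %, left-handed substrate / %): 8.00: 0, 48; 20.0: 1, 49; 40.0: 3, 47; 60.0: 2, 45; 80.0: 6, 40; 120: 8, 38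

(readings scatter by 2 percentage points)

- Thursday's: at 25 h add free catalyst, 100% of the amount charged, then wait 2.0 d
- Friday's: change nothing and wait 2.0 d more
- Tuesday's: at 25 h add coupling partner, 50.0% of the amount charged, then wait 2.0 d
- Monday's: at 25 h take out 90% of the left-handed product then present, then wait 2.0 d

- free catalyst is single-handed; left-handed substrate and right-handed substrate are mirror images of each other, charged as a racemate, each of them at the stated concentration
- left-handed product that was removed still counts
- reactions considered so far: coupling partner + free catalyst -> spent catalyst B; coupling partner + free catalyst + left-handed substrate -> free catalyst + left-handed product; free catalyst + impurity -> spent catalyst C; free catalyst -> spent catalyst A; coupling partner + free catalyst + right-handed substrate -> free catalyst + right-handed product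
- additions bring no volume worth counting

1. left-handed product, in percent of the left-handed substrate and right-handed substrate together first charged, at 25 h
2. which option adds most left-handed product ("none" when 2 percentage points or less is all one gets) (Thursday's / Friday's / Tuesday's / Monday's / none)
3. left-handed product present, with what was taken out counted in, in percent of the left-handed substrate and right-handed substrate together first charged, after Thursday's
4. left-handed product present, with what was taken out counted in, in percent of the left-handed substrate and right-handed substrate together first charged, after Friday's

1. First estimate: in the spring run the left-handed product is flat at 22% from 8.00 h to 25.0 h, so we take that for "now". Flat could mean a dead catalyst or a missing reagent.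

2. Objection: has the coupling partner gone? That product used 0.110 M of 0.375 M. If we guess that the right-handed substrate turned over no faster, 41.3% to 70.7% of the partner remains, so we blame the catalyst.

3. Does the whole charge count? Early rates, spring over summer, stand at 2.50. The charges stand at 1.50, but charges less impurity at 2.21, so we count 0.730 mM as live in the spring flask.

4. At fixed c(coupling partner) the left-handed substrate falls pseudo-first-order in catalyst exposure, so turnovers are counted on a log scale. We keep 0.794 mM⁻¹ as the turnover dose L, that is ln of c(left-handed substrate) at the start over that at the stop, per mM of live catalyst.

5. Waiting, more partner and removing product add no catalyst, which leaves Thursday's. The first charge of 1.2 mM stood above the impurity charge of 0.47 mM, so we count the fresh 1.2 mM as live, and by L it acts on the remaining left-handed substrate, 28.0%, which gives 39.2%.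

6. Objection: the fresh dose meets less partner than the first did. Scaling L by partner at 25 h over its mean in the first round gives 34.0% to 37.3%.

7. The forecast says 22.5% now, Thursday's as best, 27% after Thursday's and 22.8% after Friday's, arguing “Fresh catalyst uses the remaining partner”. Our range lies higher.

8. The flask gives 22.5% now, and Thursday's is best. Thursday's reaches 35.1%, a gain of 13 percentage points, and Friday's stays at 22.5%.

    coupling partner + free catalyst → spent catalyst B (k = 0.00470 L mol⁻¹ min⁻¹)
    coupling partner + free catalyst + left-handed substrate → free catalyst + left-handed product (k = 24.0 L² mol⁻² min⁻¹)
    free catalyst + impurity → spent catalyst C (k = 2100 L mol⁻¹ min⁻¹)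
    free catalyst → spent catalyst A (k = 0.00700 min⁻¹)
    coupling partner + free catalyst + right-handed substrate → free catalyst + right-handed product (k = 7.10 L² mol⁻² min⁻¹)

Thursday's fresh dose earned 0.508 mM⁻¹, less than L, with 59.1% of the partner left at 25.0 h. The decay of free catalyst to spent catalyst A is the largest single effect on Thursday's gain: without that step the same flask holds 43.2% of left-handed product at 25 h, against 22.5%, and gains 3.6 points from Thursday's, against 13 points. For the summer flask, L on its live catalyst gives 11.5% of left-handed product, and that run carried to 25 h stands at 13.1%.

The numbers in the tables come from a simulation for substances that don't exist; the scatter is artificial.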